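The decalin is cut at C-2–C-3 of ring B. One intramolecular Michael addition of a methyl ketone enolate to a ring-A-bound butenedioate closes ring B and, because C-1 and C-2 then sit next to esters and C-4a next to the C-4 ketone, lets these centres settle by equilibration into the all-equatorial trans-decalin; this is the arrangement of the target (C-1 propenyl, C-2 acyl and C-7 methyl equatorial, H-4a/H-8a trans). The precursor is a trans-2-acetyl-5-methylcyclohexane from (S)-citronellal carrying a methyl/tert-butyl butenedioate on C-8a. The esters are later differentiated and a separately built epoxy-diol pyridine is joined at C-2.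

Key step: step 8

Numbering used below: decalin C-1 (propenyl), C-2 (acyl), C-3=C-4 (4-methyl), C-4a, C-5 to C-8 (7-methyl), C-8a; cyclohexyl unit C-1′ (bonded to pyridone C-5), C-2′/C-3′ (epoxide), C-4′ (secondary carbinol).
Remark: the olefination in step 6 may give both alkene isomers; 10, 11 and 12 are drawn E, and either isomer converges in step 8.
Assumption: 1,4-dioxaspiro[4.5]dec-6-en-8-one (22) is taken as a catalogue compound.

Step 1
Reactants: 1 (S)-citronellal; 2 dimethyl malonate
Product: 3 dimethyl 2-[(3S)-3,7-dimethyloct-6-enylidene]malonate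
Conditions: piperidinium acetate (10 mol %), 4 Å sieves, CH2Cl2, 0 °C → rt
Reagents that add atoms: none
Why: Knoevenagel condensation of an α-unbranched aldehyde with a malonate under amine-salt catalysis, which leaves the existing stereocentre (future C-7) untouched.

Step 2
Reactants: 3 dimethyl 2-[(3S)-3,7-dimethyloct-6-enylidene]malonate
Product: 4 dimethyl 2-[(1S,2S,5S)-2-isopropenyl-5-methylcyclohexyl]malonate
Conditions: FeCl3 on Al2O3 (0.2 equiv FeCl3), CH2Cl2, −78 °C → rt
Reagents that add atoms: none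
Why: Lewis-acid-promoted intramolecular ene reaction of the alkylidene malonate through a chair-like transition state with the methyl group equatorial, which should give the 1,2-trans all-equatorial ring A and so sets C-8a and C-4a relative to C-7.

Step 3
Reactants: 4 dimethyl 2-[(1S,2S,5S)-2-isopropenyl-5-methylcyclohexyl]malonate
Product: 5 methyl 2-[(1R,2S,5S)-2-isopropenyl-5-methylcyclohexyl]acetate
Conditions: LiCl, H2O, DMSO, 150 °C
Reagents that add atoms: none
Why: Krapcho dealkoxycarbonylation of a malonate (chloride demethylation, then decarboxylation), which does not affect the ring stereocentres or the isopropenyl group.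

Step 4
Reactants: 5 methyl 2-[(1R,2S,5S)-2-isopropenyl-5-methylcyclohexyl]acetate
Product: 7 methyl 2-hydroxy-2-[(1S,2S,5S)-2-isopropenyl-5-methylcyclohexyl]acetate (both carbinol epimers), via potassium enolate 6 (not isolated)
Conditions: KN(SiMe3)2, THF, −78 °C; 3-phenyl-2-(phenylsulfonyl)oxaziridine, −78 °C; AcOH
Reagents that add atoms: 3-phenyl-2-(phenylsulfonyl)oxaziridine, O=S(=O)(c1ccccc1)N1OC1c1ccccc1
Why: Electrophilic hydroxylation of an ester enolate with an N-sulfonyloxaziridine; the new carbinol centre need not be controlled because step 5 oxidises it.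

Step 5
Reactants: 7 methyl 2-hydroxy-2-[(1S,2S,5S)-2-isopropenyl-5-methylcyclohexyl]acetate
Product: 8 methyl 2-[(1S,2S,5S)-2-isopropenyl-5-methylcyclohexyl]-2-oxoacetate
Conditions: Dess–Martin periodinane, CH2Cl2, rt
Reagents that add atoms: none
Why: Dess–Martin oxidation of an α-hydroxy ester to the α-keto ester under neutral conditions, with the equatorial C-8a substituent being the thermodynamic epimer in any case.

Step 6
Reactants: 8 methyl 2-[(1S,2S,5S)-2-isopropenyl-5-methylcyclohexyl]-2-oxoacetate; 9 (tert-butoxycarbonylmethylene)triphenylphosphorane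
Product: 10 4-tert-butyl 1-methyl (E)-2-[(1S,2S,5S)-2-isopropenyl-5-methylcyclohexyl]but-2-enedioate
Conditions: CH2Cl2, rt
Reagents that add atoms: none
Why: Wittig olefination of the activated α-keto ester carbonyl with a stabilised ylide, run at room temperature so that a thermal carbonyl-ene reaction with the isopropenyl group is avoided.

Step 7
Reactants: 10 4-tert-butyl 1-methyl (E)-2-[(1S,2S,5S)-2-isopropenyl-5-methylcyclohexyl]but-2-enedioate
Product: 12 4-tert-butyl 1-methyl (E)-2-[(1S,2S,5S)-2-acetyl-5-methylcyclohexyl]but-2-enedioate, via ozonide 11 (not isolated)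
Conditions: O3 (1 equiv), CH2Cl2, −78 °C; PPh3, −78 °C → rt
Reagents that add atoms: ozone, O=[O+][O-]
Why: Ozonolysis with reductive work-up, chemoselective because the electron-rich 1,1-disubstituted alkene reacts far faster with the electrophilic ozone than the electron-poor butenedioate.

Step 8
Reactants: 12 4-tert-butyl 1-methyl (E)-2-[(1S,2S,5S)-2-acetyl-5-methylcyclohexyl]but-2-enedioate
Product: 13 2-tert-butyl 1-methyl 7-methyl-4-oxodecahydronaphthalene-1,2-dicarboxylate (trans-fused; H-1 H-2 H-4a H-7 H-8a all axial)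
Conditions: t-BuOK (0.2 equiv), t-BuOH/THF, 0 °C → rt; AcOH
Reagents that add atoms: none
Why: Catalytic t-BuOK reversibly forms the methyl ketone enolate (C-3), which adds to C-2, the unsubstituted β-carbon of the acrylate unit, and the resulting C-1 ester enolate is protonated by t-BuOH so that the alkoxide is regenerated (intramolecular Michael addition; closest known type: base-mediated 6-endo closure of ketone enolates onto alkylidene diesters to give decalones). Ring B closes in the 6-endo-trig (enolendo) mode, forming only the C-2–C-3 bond. C-1 and C-2 each lie α to an ester and C-4a α to the C-4 ketone, so all three are set by enolisation and reprotonation and should settle equatorial (1,2-trans diester, trans ring fusion), with the equatorial C-7 methyl of ring A as the fixed reference; C-8a, transiently labile as the γ-position of the butenedioate, is held in the trans arrangement because only that isomer reaches the strain-free trans-decalone. The step needs 6-endo over 5-exo closure and C-alkylation over acylation by the methyl ester: attack at the substituted alkene carbon would build a quaternary centre in a strained hydrindanone and is reversible, while a substoichiometric base in a protic medium cannot drive a Claisen condensation. Both alkene isomers of 12 give the same enolate after addition and hence the same product.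

Step 9
Reactants: 13 2-tert-butyl 1-methyl 7-methyl-4-oxodecahydronaphthalene-1,2-dicarboxylate
Product: 15 2-tert-butyl 1-methyl 7-methyl-4-(trifluoromethylsulfonyloxy)-1,2,4a,5,6,7,8,8a-octahydronaphthalene-1,2-dicarboxylate, via potassium enolate 14 (not isolated)
Conditions: KN(SiMe3)2 (1.1 equiv), THF, −78 °C; PhNTf2, −78 → 0 °C
Reagents that add atoms: N-phenylbis(trifluoromethanesulfonimide), O=S(=O)(N(c1ccccc1)S(=O)(=O)C(F)(F)F)C(F)(F)F
Why: Kinetic deprotonation by the bulky amide at the C-3 methylene (faster than at the C-4a methine or the less acidic ester α-positions) and O-sulfonylation give the enol triflate, fixing the double bond at C-3/C-4.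

Step 10
Reactants: 15 2-tert-butyl 1-methyl 7-methyl-4-(trifluoromethylsulfonyloxy)-1,2,4a,5,6,7,8,8a-octahydronaphthalene-1,2-dicarboxylate
Product: 16 2-tert-butyl 1-methyl 4,7-dimethyl-1,2,4a,5,6,7,8,8a-octahydronaphthalene-1,2-dicarboxylate
Conditions: Pd(PPh3)4 (5 mol %), MeZnCl (2 equiv), THF, rt → 50 °C
Reagents that add atoms: methylzinc chloride, C[Zn]Cl
Why: Negishi cross-coupling of an alkenyl triflate with a methylzinc reagent, neutral conditions under which both esters and their α-stereocentres survive.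

Step 11
Reactants: 16 2-tert-butyl 1-methyl 4,7-dimethyl-1,2,4a,5,6,7,8,8a-octahydronaphthalene-1,2-dicarboxylate
Product: 17 tert-butyl 1-(hydroxymethyl)-4,7-dimethyl-1,2,4a,5,6,7,8,8a-octahydronaphthalene-2-carboxylate
Conditions: LiBH4, MeOH (1 equiv), THF, 0 °C → rt
Reagents that add atoms: none
Why: Chemoselective hydride reduction, since LiBH4 reduces a methyl ester but not the hindered tert-butyl ester.

Step 12
Reactants: 17 tert-butyl 1-(hydroxymethyl)-4,7-dimethyl-1,2,4a,5,6,7,8,8a-octahydronaphthalene-2-carboxylate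
Product: 18 tert-butyl 1-formyl-4,7-dimethyl-1,2,4a,5,6,7,8,8a-octahydronaphthalene-2-carboxylate
Conditions: Dess–Martin periodinane, pyridine, CH2Cl2, 0 °C → rt
Reagents that add atoms: none
Why: Dess–Martin oxidation of a primary alcohol to the aldehyde, whose equatorial C-1 configuration is also the thermodynamic one.

Step 13
Reactants: 18 tert-butyl 1-formyl-4,7-dimethyl-1,2,4a,5,6,7,8,8a-octahydronaphthalene-2-carboxylate
Product: 19 tert-butyl 4,7-dimethyl-1-[(E)-prop-1-enyl]-1,2,4a,5,6,7,8,8a-octahydronaphthalene-2-carboxylate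
Conditions: 5-(ethylsulfonyl)-1-phenyl-1H-tetrazole, KN(SiMe3)2, DME, −60 °C; then 18, −60 °C → rt
Reagents that add atoms: 5-(ethylsulfonyl)-1-phenyl-1H-tetrazole, CCS(=O)(=O)c1nnnn1-c1ccccc1
Why: Julia–Kocienski olefination, which with a 1-phenyltetrazolyl sulfone and a potassium base in DME should give the E-propenyl group from an α-branched aldehyde.

Step 14
Reactants: 19 tert-butyl 4,7-dimethyl-1-[(E)-prop-1-enyl]-1,2,4a,5,6,7,8,8a-octahydronaphthalene-2-carboxylate
Product: 20 [4,7-dimethyl-1-[(E)-prop-1-enyl]-1,2,4a,5,6,7,8,8a-octahydronaphthalen-2-yl]methanol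
Conditions: LiAlH4, THF, 0 °C → rt; aq. NaOH work-up
Reagents that add atoms: none
Why: LiAlH4 reduction of the tert-butyl ester to the primary alcohol, to which the two isolated alkenes are inert.

Step 15
Reactants: 20 [4,7-dimethyl-1-[(E)-prop-1-enyl]-1,2,4a,5,6,7,8,8a-octahydronaphthalen-2-yl]methanol
Product: 21 4,7-dimethyl-1-[(E)-prop-1-enyl]-1,2,4a,5,6,7,8,8a-octahydronaphthalene-2-carbaldehyde
Conditions: Dess–Martin periodinane, pyridine, CH2Cl2, 0 °C
Reagents that add atoms: none
Why: Dess–Martin oxidation under buffered, non-basic conditions, so the β,γ-unsaturated aldehyde should neither conjugate nor lose its equatorial C-2 configuration.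

Step 16
Reactants: 22 1,4-dioxaspiro[4.5]dec-6-en-8-one
Product: 23 (R)-1,4-dioxaspiro[4.5]dec-6-en-8-ol
Conditions: RuCl(p-cymene)[(R,R)-TsDPEN] (1 mol %), KOH (2 mol %), i-PrOH, rt
Reagents that add atoms: none
Why: Noyori asymmetric transfer hydrogenation of the enone carbonyl (1,2-reduction), in which the alkene takes the place of the aryl group of an aryl ketone so that the R,R ligand should deliver the R carbinol (future C-4′).

Step 17
Reactants: 23 (R)-1,4-dioxaspiro[4.5]dec-6-en-8-ol
Product: 24 (R)-8-(tert-butyldimethylsilyloxy)-1,4-dioxaspiro[4.5]dec-6-ene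
Conditions: t-BuMe2SiCl, imidazole, DMF, rt
Reagents that add atoms: tert-butyldimethylsilyl chloride, CC(C)(C)[Si](C)(C)Cl
Why: Standard silylation of a secondary alcohol, which does not touch the stereocentre.

Step 18
Reactants: 24 (R)-8-(tert-butyldimethylsilyloxy)-1,4-dioxaspiro[4.5]dec-6-ene
Product: 25 (R)-4-(tert-butyldimethylsilyloxy)cyclohex-2-en-1-one
Conditions: PPTS (cat.), acetone/H2O, 50 °C
Reagents that add atoms: water, O
Why: Mild acid-catalysed acetal hydrolysis, under which the allylic dioxolane should open while the silyl ether stays in place.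

Step 19
Reactants: 26 5-bromo-2,4-dichloropyridine
Product: 27 5-bromo-2,4-bis[2-(trimethylsilyl)ethoxy]pyridine
Conditions: Me3SiCH2CH2OH (2.5 equiv), NaH (2.6 equiv), DMF, 0 → 70 °C
Reagents that add atoms: 2-(trimethylsilyl)ethanol, C[Si](C)(C)CCO
Why: Twofold nucleophilic aromatic substitution (addition–elimination) at C-4 and then C-2, the positions activated by the ring nitrogen, while the C-5 bromide is not activated and stays.

Step 20
Reactants: 27 5-bromo-2,4-bis[2-(trimethylsilyl)ethoxy]pyridine; 25 (R)-4-(tert-butyldimethylsilyloxy)cyclohex-2-en-1-one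
Product: 30 5-[4-(tert-butyldimethylsilyloxy)-1-(triethylsilyloxy)cyclohex-2-en-1-yl]-2,4-bis[2-(trimethylsilyl)ethoxy]pyridine (silyloxy groups cis), via aryllithium 28 (not isolated), via lithium alkoxide 29 (not isolated)
Conditions: n-BuLi (1.05 equiv), THF, −78 °C; 25, −78 °C; Et3SiOTf, −78 → 0 °C
Reagents that add atoms: triethylsilyl trifluoromethanesulfonate, CC[Si](CC)(CC)OS(=O)(=O)C(F)(F)F
Why: Bromine–lithium exchange, 1,2-addition of the aryllithium to the enone carbonyl and O-silylation of the alkoxide, in which axial attack anti to the pseudoaxial C-4′ silyloxy group should place the new C-1′ oxygen cis to the C-4′ oxygen, the minor 1′-epimer being removed by chromatography.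

Step 21
Reactants: 30 5-[4-(tert-butyldimethylsilyloxy)-1-(triethylsilyloxy)cyclohex-2-en-1-yl]-2,4-bis[2-(trimethylsilyl)ethoxy]pyridine
Product: 31 5-[5-(tert-butyldimethylsilyloxy)-2-(triethylsilyloxy)-7-oxabicyclo[4.1.0]heptan-2-yl]-2,4-bis[2-(trimethylsilyl)ethoxy]pyridine (epoxide trans to both silyloxy groups)
Conditions: CF3CO2H (1.05 equiv), then mCPBA (1.5 equiv), CH2Cl2, 0 °C → rt; aq. NaHCO3
Reagents that add atoms: 3-chloroperoxybenzoic acid, OOC(=O)c1cccc(Cl)c1
Why: Prilezhaev (peracid) epoxidation with the pyridine held as its trifluoroacetate salt against N-oxidation, where in the half-chair with the tertiary OSiEt3 pseudoaxial and the pyridyl group pseudoequatorial both silyloxy groups shield the lower face, so oxygen should arrive on the upper face and set C-2′ and C-3′ trans to both C–O bonds.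

Step 22
Reactants: 31 5-[5-(tert-butyldimethylsilyloxy)-2-(triethylsilyloxy)-7-oxabicyclo[4.1.0]heptan-2-yl]-2,4-bis[2-(trimethylsilyl)ethoxy]pyridine (1.5 equiv); 21 4,7-dimethyl-1-[(E)-prop-1-enyl]-1,2,4a,5,6,7,8,8a-octahydronaphthalene-2-carbaldehyde
Product: 33 pyridin-3-yl decalin-2-yl carbinol (both carbinol epimers), via 3-lithiopyridine 32 (not isolated)
Conditions: n-BuLi (1.05 equiv to 31), THF, −78 → −40 °C; 21, −78 °C; AcOH
Reagents that add atoms: none
Why: Directed ortho-lithiation at pyridine C-3, the position flanked by both alkoxy groups, and addition of the aryllithium to the aldehyde at low temperature, the carbinol configuration being irrelevant because step 23 oxidises it.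

Step 23
Reactants: 33 pyridin-3-yl decalin-2-yl carbinol
Product: 34 fully protected ketone (3-acyl-2,4-bis[2-(trimethylsilyl)ethoxy]pyridine)
Conditions: Dess–Martin periodinane, pyridine, CH2Cl2, rt
Reagents that add atoms: none
Why: Dess–Martin oxidation of the hindered secondary carbinol to the aryl ketone under buffered conditions that spare the epoxide, silyl ethers and the equatorial C-2 centre.

Step 24
Reactants: 34 fully protected ketone
Product: 35 target CNP0494338.1
Conditions: n-Bu4NF/AcOH (1:1, excess), THF, 0 °C → rt (40 °C if needed)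
Reagents that add atoms: none
Why: Fluoride-induced cleavage of both silyl ethers together with β-elimination of the two 2-(trimethylsilyl)ethyl ethers (loss of ethene and Me3SiF) to unveil the 4-hydroxy-2-pyridone, buffered with AcOH so that no alkoxide can trigger epoxide migration (Payne rearrangement).

Compound list
1 | (S)-citronellal | O=CC[C@@H](C)CCC=C(C)C | starting material
2 | dimethyl malonate | COC(=O)CC(=O)OC | starting material
3 | dimethyl 2-[(3S)-3,7-dimethyloct-6-enylidene]malonate | COC(=O)C(=CC[C@@H](C)CCC=C(C)C)C(=O)OC | intermediate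
4 | dimethyl 2-[(1S,2S,5S)-2-isopropenyl-5-methylcyclohexyl]malonate (all ring substituents equatorial) | COC(=O)C(C(=O)OC)[C@H]1C[C@@H](C)CC[C@@H]1C(C)=C | intermediate
5 | methyl 2-[(1R,2S,5S)-2-isopropenyl-5-methylcyclohexyl]acetate | COC(=O)C[C@H]1C[C@@H](C)CC[C@@H]1C(C)=C | intermediate
6 | potassium enolate of 5 | COC([O-])=C[C@H]1C[C@@H](C)CC[C@@H]1C(C)=C.[K+] | intermediate
7 | methyl 2-hydroxy-2-[(1S,2S,5S)-2-isopropenyl-5-methylcyclohexyl]acetate (carbinol epimers) | COC(=O)C(O)[C@H]1C[C@@H](C)CC[C@@H]1C(C)=C | intermediate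
8 | methyl 2-[(1S,2S,5S)-2-isopropenyl-5-methylcyclohexyl]-2-oxoacetate | COC(=O)C(=O)[C@H]1C[C@@H](C)CC[C@@H]1C(C)=C | intermediate
9 | (tert-butoxycarbonylmethylene)triphenylphosphorane | CC(C)(C)OC(=O)C=P(c1ccccc1)(c1ccccc1)c1ccccc1 | starting material
10 | 4-tert-butyl 1-methyl (E)-2-[(1S,2S,5S)-2-isopropenyl-5-methylcyclohexyl]but-2-enedioate | COC(=O)/C(=C/C(=O)OC(C)(C)C)[C@H]1C[C@@H](C)CC[C@@H]1C(C)=C | intermediate
11 | ozonide (3-methyl-1,2,4-trioxolan-3-yl compound) of 10 | COC(=O)/C(=C/C(=O)OC(C)(C)C)[C@H]1C[C@@H](C)CC[C@@H]1C1(C)OCOO1 | intermediate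
12 | 4-tert-butyl 1-methyl (E)-2-[(1S,2S,5S)-2-acetyl-5-methylcyclohexyl]but-2-enedioate | COC(=O)/C(=C/C(=O)OC(C)(C)C)[C@H]1C[C@@H](C)CC[C@@H]1C(C)=O | intermediate
13 | 2-tert-butyl 1-methyl 7-methyl-4-oxodecahydronaphthalene-1,2-dicarboxylate (trans-fused; esters and 7-methyl equatorial) | COC(=O)[C@@H]1[C@H]2C[C@@H](C)CC[C@@H]2C(=O)C[C@H]1C(=O)OC(C)(C)C | intermediate
14 | potassium C-3/C-4 enolate of 13 | COC(=O)[C@@H]1[C@H]2C[C@@H](C)CC[C@@H]2C([O-])=C[C@H]1C(=O)OC(C)(C)C.[K+] | intermediate
15 | C-4 enol triflate of 13 (C-3=C-4) | COC(=O)[C@@H]1[C@H]2C[C@@H](C)CC[C@@H]2C(OS(=O)(=O)C(F)(F)F)=C[C@H]1C(=O)OC(C)(C)C | intermediate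
16 | 2-tert-butyl 1-methyl 4,7-dimethyl-1,2,4a,5,6,7,8,8a-octahydronaphthalene-1,2-dicarboxylate | COC(=O)[C@@H]1[C@H]2C[C@@H](C)CC[C@@H]2C(C)=C[C@H]1C(=O)OC(C)(C)C | intermediate
17 | tert-butyl 1-(hydroxymethyl)-4,7-dimethyl-1,2,4a,5,6,7,8,8a-octahydronaphthalene-2-carboxylate | OC[C@@H]1[C@H]2C[C@@H](C)CC[C@@H]2C(C)=C[C@H]1C(=O)OC(C)(C)C | intermediate
18 | tert-butyl 1-formyl-4,7-dimethyl-1,2,4a,5,6,7,8,8a-octahydronaphthalene-2-carboxylate | O=C[C@@H]1[C@H]2C[C@@H](C)CC[C@@H]2C(C)=C[C@H]1C(=O)OC(C)(C)C | intermediate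
19 | tert-butyl 4,7-dimethyl-1-[(E)-prop-1-enyl]-1,2,4a,5,6,7,8,8a-octahydronaphthalene-2-carboxylate | C/C=C/[C@@H]1[C@H]2C[C@@H](C)CC[C@@H]2C(C)=C[C@H]1C(=O)OC(C)(C)C | intermediate
20 | [4,7-dimethyl-1-[(E)-prop-1-enyl]-1,2,4a,5,6,7,8,8a-octahydronaphthalen-2-yl]methanol | C/C=C/[C@@H]1[C@H]2C[C@@H](C)CC[C@@H]2C(C)=C[C@H]1CO | intermediate
21 | 4,7-dimethyl-1-[(E)-prop-1-enyl]-1,2,4a,5,6,7,8,8a-octahydronaphthalene-2-carbaldehyde | C/C=C/[C@@H]1[C@H]2C[C@@H](C)CC[C@@H]2C(C)=C[C@H]1C=O | intermediate
22 | 1,4-dioxaspiro[4.5]dec-6-en-8-one | O=C1CCC2(OCCO2)C=C1 | starting material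
23 | (R)-1,4-dioxaspiro[4.5]dec-6-en-8-ol | O[C@@H]1CCC2(OCCO2)C=C1 | intermediate
24 | (R)-8-(tert-butyldimethylsilyloxy)-1,4-dioxaspiro[4.5]dec-6-ene | CC(C)(C)[Si](C)(C)O[C@@H]1CCC2(OCCO2)C=C1 | intermediate
25 | (R)-4-(tert-butyldimethylsilyloxy)cyclohex-2-en-1-one | CC(C)(C)[Si](C)(C)O[C@@H]1CCC(=O)C=C1 | intermediate
26 | 5-bromo-2,4-dichloropyridine | Clc1cc(Cl)c(Br)cn1 | starting material
27 | 5-bromo-2,4-bis[2-(trimethylsilyl)ethoxy]pyridine | C[Si](C)(C)CCOc1cc(OCC[Si](C)(C)C)c(Br)cn1 | intermediate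
28 | 5-lithio-2,4-bis[2-(trimethylsilyl)ethoxy]pyridine | C[Si](C)(C)CCOc1cc(OCC[Si](C)(C)C)c([Li])cn1 | intermediate
29 | lithium alkoxide of the 1,2-adduct of 28 and 25 | C[Si](C)(C)CCOc1cc(OCC[Si](C)(C)C)c(cn1)[C@]1([O-])CC[C@@H](O[Si](C)(C)C(C)(C)C)C=C1.[Li+] | intermediate
30 | 5-[4-(tert-butyldimethylsilyloxy)-1-(triethylsilyloxy)cyclohex-2-en-1-yl]-2,4-bis[2-(trimethylsilyl)ethoxy]pyridine (silyloxy groups cis) | C[Si](C)(C)CCOc1cc(OCC[Si](C)(C)C)c(cn1)[C@]1(O[Si](CC)(CC)CC)CC[C@@H](O[Si](C)(C)C(C)(C)C)C=C1 | intermediate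
31 | 5-[5-(tert-butyldimethylsilyloxy)-2-(triethylsilyloxy)-7-oxabicyclo[4.1.0]heptan-2-yl]-2,4-bis[2-(trimethylsilyl)ethoxy]pyridine (epoxide trans to both silyloxy groups) | C[Si](C)(C)CCOc1cc(OCC[Si](C)(C)C)c(cn1)[C@]1(O[Si](CC)(CC)CC)CC[C@@H](O[Si](C)(C)C(C)(C)C)[C@@H]2O[C@@H]21 | intermediate
32 | 3-lithio derivative of 31 | [Li]c1c(OCC[Si](C)(C)C)c(cnc1OCC[Si](C)(C)C)[C@]1(O[Si](CC)(CC)CC)CC[C@@H](O[Si](C)(C)C(C)(C)C)[C@@H]2O[C@@H]21 | intermediate
33 | carbinol from 32 and 21 (carbinol epimers) | C/C=C/[C@@H]1[C@H]2C[C@@H](C)CC[C@@H]2C(C)=C[C@H]1C(O)c1c(OCC[Si](C)(C)C)c([C@]2(O[Si](CC)(CC)CC)CC[C@@H](O[Si](C)(C)C(C)(C)C)[C@@H]3O[C@@H]32)cnc1OCC[Si](C)(C)C | intermediate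
34 | fully protected ketone | C/C=C/[C@@H]1[C@H]2C[C@@H](C)CC[C@@H]2C(C)=C[C@H]1C(=O)c1c(OCC[Si](C)(C)C)c([C@]2(O[Si](CC)(CC)CC)CC[C@@H](O[Si](C)(C)C(C)(C)C)[C@@H]3O[C@@H]32)cnc1OCC[Si](C)(C)C | intermediate
35 | CNP0494338.1 | C/C=C/[C@@H]1[C@H]2C[C@@H](C)CC[C@@H]2C(C)=C[C@H]1C(=O)c1c(O)c([C@]2(O)CC[C@@H](O)[C@@H]3O[C@@H]32)c[nH]c1=O | target

Total step count: 24.
Longest linear sequence: 18 steps (steps 1–15, then 22–24).

Steps most likely to fail

First, step 8. The closure may stall at a kinetic product (axial ester at C-1, cis fusion or the five-membered adduct), or acylation of the enolate by the methyl ester may consume the catalytic base. The fallback sets out from 12 and returns at 13. It forms the C-2–C-3 bond without any alkoxide, as an enamine Michael addition with catalytic pyrrolidine/AcOH in CHCl3 at 40 °C: the less substituted enamine of the methyl ketone adds to C-2 and is hydrolysed on work-up. This may deliver the decalone partly as the C-1 epimer of 13 F1; catalytic DBU in toluene would then epimerise F1 to 13.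

Second, step 21. Oxygen transfer may go to the pyridine nitrogen, or face selection at the alkene may erode. The fallback sets out from 30 and returns at 31. Osmylation (OsO4 cat., N-methylmorpholine N-oxide, acetone/H2O) does not oxidise the pyridine and responds even more strongly to the two allylic silyloxy groups, so it should give the 2′,3′-cis-diol F2 on the upper face. MeC(OMe)3 with catalytic PPTS converts it into the cyclic orthoacetate F3. Me3SiCl opens this with inversion at C-3′ to the 3′-chloro-2′-acetate F4. K2CO3 in MeOH then closes the epoxide by a second inversion at the same carbon, so the oxygen stays on the face chosen by OsO4 and 31 results.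

Third, step 22. Lithiation at C-3 may be incomplete, n-BuLi may attack the epoxide, or the aryllithium may enolise the aldehyde instead of adding. The fallback sets out from 31 and returns at 33. Electrophilic iodination with N-iodosuccinimide in MeCN at C-3, the only free position ortho to both alkoxy groups, gives the 3-iodopyridine F5. Iodine–magnesium exchange with i-PrMgCl·LiCl (THF, −20 °C) gives the arylmagnesium chloride F6, a less basic nucleophile that tolerates the epoxide. Addition of 21 and an AcOH quench give 33.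

Further compounds
F1 | step 8 | C-1 epimer of 13 (axial methyl ester) | COC(=O)[C@H]1[C@H]2C[C@@H](C)CC[C@@H]2C(=O)C[C@H]1C(=O)OC(C)(C)C
F2 | step 21 | 2′,3′-cis-diol from 30 (both hydroxyls trans to the silyloxy groups) | C[Si](C)(C)CCOc1cc(OCC[Si](C)(C)C)c(cn1)[C@]1(O[Si](CC)(CC)CC)CC[C@@H](O[Si](C)(C)C(C)(C)C)[C@H](O)[C@@H]1O
F3 | step 21 | cyclic methyl orthoacetate of F2 | C[Si](C)(C)CCOc1cc(OCC[Si](C)(C)C)c(cn1)[C@]1(O[Si](CC)(CC)CC)CC[C@@H](O[Si](C)(C)C(C)(C)C)[C@@H]2OC(C)(OC)O[C@H]12
F4 | step 21 | 3′-chloro-2′-acetate (chloride trans to the acetate) | C[Si](C)(C)CCOc1cc(OCC[Si](C)(C)C)c(cn1)[C@]1(O[Si](CC)(CC)CC)CC[C@@H](O[Si](C)(C)C(C)(C)C)[C@@H](Cl)[C@@H]1OC(C)=O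
F5 | step 22 | 3-iodo derivative of 31 | Ic1c(OCC[Si](C)(C)C)c(cnc1OCC[Si](C)(C)C)[C@]1(O[Si](CC)(CC)CC)CC[C@@H](O[Si](C)(C)C(C)(C)C)[C@@H]2O[C@@H]21
F6 | step 22 | pyridin-3-ylmagnesium chloride from F5 | Cl[Mg]c1c(OCC[Si](C)(C)C)c(cnc1OCC[Si](C)(C)C)[C@]1(O[Si](CC)(CC)CC)CC[C@@H](O[Si](C)(C)C(C)(C)C)[C@@H]2O[C@@H]21
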